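It is easy to read Friday's 1.50 Z per G as an excess, but that count stops at the first step.

| flask | G | Z | time |
|---|---|---|---|
| Friday's | 0.48 M (fed, over 1.0 h) | 0.720 M | 2.0 h |
| Tuesday's | 0.48 M (fed, over 1.0 h) | 1.10 M | 2.0 h |
| Monday's | 0.48 M (fed, over 1.0 h) | 1.60 M | 2.0 h |

- part of the G that has reacted at the end, Friday's
- part of the G that has reacted at the end, Tuesday's
- part of the G that has reacted at the end, Monday's
- what raising the concentration of Z from its lowest to its highest value here does to the part of the G that has reacted (changes below 5 percentage points count as none) (it falls / no change / it rises)

    G + Z ⇌ X + E (K1 = 2.09, k1 = 0.0110 /M/min)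
    Z + X ⇌ Z.X, settled at all times (K2 = 5800 /M)
    Z + E → Z.E (k3 = 0.131 /M/min)

In Friday's flask, the equilibrium constant of the binding step times Z is 4200 at the start, so X goes on to Z.X as it forms. E has a half-life of 0.12 h against 1.5 h for G, so E goes on to Z.E, and the first step is the rate-limiting step. Each G that reacts therefore costs about 3 Z.

That makes 2.00 for Friday's flask the Z bill, the fraction of its own Z charge that the whole of G would cost at that price. Tuesday's bill is 1.31 and Monday's 0.900. Friday's and Tuesday's bills exceed one, so at that price Z is the limiting reagent in those two flasks.

Now let x be the fraction of G reacted. A portion of G spends 90.0 min in the flask on average. At full Z, Friday's exposure, k1 times Z times that time, is 0.713, and one minus its negative exponential gives x = 51.0%. But that reaction spends Z, so you put x back, lower Z's mean fraction by 0.5 times the bill times x, and go round again. Friday's x runs 29.5%, 39.5%, 35.0%, 37.1%, closing near 36.0%. Rounds begun at x = 0.5 give 51.3% for Tuesday's and 67.2% for Monday's.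

The forecast, holding that “each G reacted costs almost 3 Z”, gave 35%, 48.5% and 63%, each below my figure, and its verdict on more Z was: it rises.

The flasks give 34.7%, 48.5% and 63.0%, so with more Z it rises, by 28 percentage points. Friday's flask ends with 35% of its Z, less than the 65% of its G. The bill leaves 30.6% of Z at that x, and Friday's E, still unpaid at 5.86% of the G charged, is worth another 3.91%. The flask like Friday's but with 2.9 M of Z has a bill of 0.497. At its 85.6% reacted, that bill leaves 57.5% of Z, and that flask holds 57.7%.

Its constants were set for the occasion; the result is computed.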